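The dihydrofuran ring (O1–C2–C3–C3a–C7a) is disconnected at the C2–C3 bond. C2–H is benzylic and α to the ring oxygen, and C3 bears a one-carbon arm that can stand at the ester level. C3 can therefore be a donor/acceptor rhodium carbene that inserts into one of the two enantiotopic OCH2 hydrogens of a 3,4-dimethoxybenzyl aryl ether. One operation closes the last ring, forms C2–C3 and sets C2 under catalyst control; ethoxide then funnels the kinetic cis ester to the trans series. The precursor is an uncyclised aryl benzyl ether carrying an α-diazo ester ortho to the ether oxygen and a cinnamate as the latent enal.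

Key step: step 4

Assumption (chemistry): the S-configured catalyst Rh2(S-PTTL)4 is taken to deliver the 2R series, by analogy with closely related ortho-benzyloxy aryldiazoacetates. Should the sense prove opposite, Rh2(R-PTTL)4 is used and nothing else changes.

Step 1
Reactants: 1 5-iodovanillin; 2 3,4-dimethoxybenzyl bromide
Product: 3 4-[(3,4-dimethoxybenzyl)oxy]-3-iodo-5-methoxybenzaldehyde
Conditions: K2CO3, DMF, 50 °C
Reagents that add atoms: none
Why: Williamson ether synthesis; the acidic phenol of 1 (ortho iodine, para formyl) is alkylated by the reactive benzylic bromide, and no stereocentre is involved.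

Step 2
Reactants: 3 4-[(3,4-dimethoxybenzyl)oxy]-3-iodo-5-methoxybenzaldehyde; 4 ethyl (triphenylphosphoranylidene)acetate
Product: 5 ethyl (E)-3-{4-[(3,4-dimethoxybenzyl)oxy]-3-iodo-5-methoxyphenyl}prop-2-enoate
Conditions: toluene, 80 °C
Reagents that add atoms: none
Why: Wittig olefination with a stabilised ylide should give the E-cinnamate through the thermodynamically preferred oxaphosphetane, leaving the aryl iodide and the benzyl ether untouched.

Step 3
Reactants: 5 ethyl (E)-3-{4-[(3,4-dimethoxybenzyl)oxy]-3-iodo-5-methoxyphenyl}prop-2-enoate; 6 ethyl diazoacetate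
Product: 7 ethyl (E)-3-{3-(1-diazo-2-ethoxy-2-oxoethyl)-4-[(3,4-dimethoxybenzyl)oxy]-5-methoxyphenyl}prop-2-enoate
Conditions: Pd(PPh3)4 (5 mol %), Ag2CO3 (0.5 equiv), Et3N, toluene, rt
Reagents that add atoms: none
Why: Pd-catalysed cross-coupling of an aryl iodide with the C–H bond of an acceptor diazo compound (oxidative addition, silver/base-assisted palladation of the diazoacetate, reductive elimination) keeps the diazo group, and room temperature should prevent Heck reaction at the trans-cinnamate and thermal loss of N2.

Step 4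
Reactants: 7 ethyl (E)-3-{3-(1-diazo-2-ethoxy-2-oxoethyl)-4-[(3,4-dimethoxybenzyl)oxy]-5-methoxyphenyl}prop-2-enoate
Product: 9 ethyl (2R,3R)-2-(3,4-dimethoxyphenyl)-5-[(E)-3-ethoxy-3-oxoprop-1-en-1-yl]-7-methoxy-2,3-dihydro-1-benzofuran-3-carboxylate (2,3-trans), via cis-diester 8 (not isolated)
Conditions: Rh2(S-PTTL)4 (2 mol %), toluene, −60 °C, slow addition of 7; then NaOEt (cat.), EtOH, 0 °C → rt
Reagents that add atoms: none
Why: Rh2(S-PTTL)4 extrudes N2 from 7 to give an electrophilic donor/acceptor rhodium carbene at the future C3, which inserts through a concerted, hydride-transfer-like three-centre transition state into one benzylic OCH2 hydrogen activated by the ether oxygen and the electron-rich 3,4-dimethoxyphenyl group. The closest known reaction type is the Rh(II)-carboxylate-catalysed enantioselective intramolecular C–H insertion of ortho-benzyloxy aryldiazoacetates to cis-2-aryl-2,3-dihydrobenzofuran-3-carboxylates. The ring O1–C2–C3–C3a–C7a is closed by 1,5 C–H insertion, which forms the C2–C3 bond with the oxygen already in place. C2 is set by the chiral phthalimido-carboxylate ligand sphere, which selects between the two enantiotopic hydrogens; C3 emerges cis under kinetic control and is then equilibrated by ethoxide through the ester enolate to the more stable 2,3-trans arrangement, C2 staying fixed because ring opening of that enolate would be a retro-5-endo-trig process. The step needs chemoselectivity for the 1,5 insertion over cyclopropanation, arene addition, carbene dimerisation and ylide formation; this should be secured by the activated C–H held five atoms away, the electron-poor trans-disubstituted cinnamate, the fact that an oxonium ylide would have to be four-membered, and slow addition at low temperature.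

Step 5
Reactants: 9 ethyl (2R,3R)-2-(3,4-dimethoxyphenyl)-5-[(E)-3-ethoxy-3-oxoprop-1-en-1-yl]-7-methoxy-2,3-dihydro-1-benzofuran-3-carboxylate
Product: 10 (E)-3-[(2R,3S)-2-(3,4-dimethoxyphenyl)-3-(hydroxymethyl)-7-methoxy-2,3-dihydro-1-benzofuran-5-yl]prop-2-en-1-ol
Conditions: DIBAL-H (6 equiv), CH2Cl2, −78 → 0 °C; aq. Rochelle salt
Reagents that add atoms: none
Why: DIBAL-H reduction should take both esters to primary alcohols, the cinnamate by clean 1,2-reduction to the allylic alcohol; C2 and C3 are untouched (the descriptor at C3 changes from R to S only through the priority change).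

Step 6
Reactants: 10 (E)-3-[(2R,3S)-2-(3,4-dimethoxyphenyl)-3-(hydroxymethyl)-7-methoxy-2,3-dihydro-1-benzofuran-5-yl]prop-2-en-1-ol
Product: 11 4-O-methylbalanophonin, (E)-3-[(2R,3S)-2-(3,4-dimethoxyphenyl)-3-(hydroxymethyl)-7-methoxy-2,3-dihydro-1-benzofuran-5-yl]prop-2-enal
Conditions: activated MnO2 (excess), CH2Cl2, rt
Reagents that add atoms: none
Why: MnO2 oxidation is selective for the allylic (cinnamyl) alcohol over the saturated primary alcohol at C3 and should retain the E geometry and both stereocentres.

Compound list
1 | 5-iodovanillin (4-hydroxy-3-iodo-5-methoxybenzaldehyde) | COc1cc(C=O)cc(I)c1O | starting material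
2 | 3,4-dimethoxybenzyl bromide | COc1ccc(CBr)cc1OC | starting material
3 | 4-[(3,4-dimethoxybenzyl)oxy]-3-iodo-5-methoxybenzaldehyde | COc1ccc(COc2c(I)cc(C=O)cc2OC)cc1OC | intermediate
4 | ethyl (triphenylphosphoranylidene)acetate | CCOC(=O)C=P(c1ccccc1)(c1ccccc1)c1ccccc1 | starting material
5 | ethyl (E)-3-{4-[(3,4-dimethoxybenzyl)oxy]-3-iodo-5-methoxyphenyl}prop-2-enoate | CCOC(=O)/C=C/c1cc(I)c(OCc2ccc(OC)c(OC)c2)c(OC)c1 | intermediate
6 | ethyl diazoacetate | CCOC(=O)C=[N+]=[N-] | starting material
7 | ethyl (E)-3-{3-(1-diazo-2-ethoxy-2-oxoethyl)-4-[(3,4-dimethoxybenzyl)oxy]-5-methoxyphenyl}prop-2-enoate | CCOC(=O)/C=C/c1cc(OC)c(OCc2ccc(OC)c(OC)c2)c(C(=[N+]=[N-])C(=O)OCC)c1 | intermediate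
8 | ethyl (2R,3S)-2-(3,4-dimethoxyphenyl)-5-[(E)-3-ethoxy-3-oxoprop-1-en-1-yl]-7-methoxy-2,3-dihydro-1-benzofuran-3-carboxylate (2,3-cis) | COc1ccc([C@@H]2Oc3c(OC)cc(/C=C/C(=O)OCC)cc3[C@@H]2C(=O)OCC)cc1OC | intermediate (not isolated)
9 | ethyl (2R,3R)-2-(3,4-dimethoxyphenyl)-5-[(E)-3-ethoxy-3-oxoprop-1-en-1-yl]-7-methoxy-2,3-dihydro-1-benzofuran-3-carboxylate (2,3-trans) | COc1ccc([C@@H]2Oc3c(OC)cc(/C=C/C(=O)OCC)cc3[C@H]2C(=O)OCC)cc1OC | intermediate
10 | (E)-3-[(2R,3S)-2-(3,4-dimethoxyphenyl)-3-(hydroxymethyl)-7-methoxy-2,3-dihydro-1-benzofuran-5-yl]prop-2-en-1-ol | COc1ccc([C@@H]2Oc3c(OC)cc(/C=C/CO)cc3[C@H]2CO)cc1OC | intermediate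
11 | 4-O-methylbalanophonin, (E)-3-[(2R,3S)-2-(3,4-dimethoxyphenyl)-3-(hydroxymethyl)-7-methoxy-2,3-dihydro-1-benzofuran-5-yl]prop-2-enal | COc1ccc([C@@H]2Oc3c(OC)cc(/C=C/C=O)cc3[C@H]2CO)cc1OC | target

Total step count: 6
Longest linear sequence: 6 steps (from 1)

Steps most likely to fail

Step 4. The chiral catalyst may discriminate poorly between the two enantiotopic benzylic hydrogens, because the carbene carries an acceptor-substituted arene and an ethyl ester; the later equilibration cannot repair a low enantiomeric purity. Intermolecular carbene capture may also compete if addition is too fast. The fallback takes stereocontrol out of the ring closure and sets out from 7. An achiral catalyst (Rh2(esp)2, CH2Cl2, 0 °C) should give the racemic cis-diester, that is 8 together with its mirror image ethyl (2S,3R)-2-(3,4-dimethoxyphenyl)-5-[(E)-3-ethoxy-3-oxoprop-1-en-1-yl]-7-methoxy-2,3-dihydro-1-benzofuran-3-carboxylate F1, which is not isolated. The same ethoxide equilibration should then give the racemic trans-diester, that is 9 together with ethyl (2S,3S)-2-(3,4-dimethoxyphenyl)-5-[(E)-3-ethoxy-3-oxoprop-1-en-1-yl]-7-methoxy-2,3-dihydro-1-benzofuran-3-carboxylate F2. Preparative chromatography on a chiral polysaccharide phase (supercritical CO2/MeOH) removes F2, and the route is rejoined at 9.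

Step 3. Oxidative addition and palladation may be slow at the iodide flanked by the benzyloxy group, so that metal-mediated decomposition of the diazo ester or its dipolar addition to the cinnamate outruns the coupling. The fallback separates C–C bond formation from diazo installation and sets out from 5. Negishi coupling with the Reformatsky reagent of ethyl bromoacetate (BrZnCH2CO2Et, Pd2(dba)3/XPhos, THF, 50 °C) should give the arylacetate ethyl (E)-3-{4-[(3,4-dimethoxybenzyl)oxy]-3-(2-ethoxy-2-oxoethyl)-5-methoxyphenyl}prop-2-enoate F3. Regitz diazo transfer (p-acetamidobenzenesulfonyl azide, DBU, MeCN, 0 °C → rt) at the benzylic α-position then returns to the route at 7.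

Step 6. The oxidation may stall on a deactivated oxidant surface or lose chemoselectivity, with competing oxidation of the saturated primary alcohol or dehydrogenation of the dihydrofuran ring. The fallback is redox-neutral and sets out from 10. Cross-metathesis with excess crotonaldehyde (Hoveyda–Grubbs second-generation catalyst, CH2Cl2, 40 °C) should exchange the CH2OH terminus of the cinnamyl alkene for CHO, giving the E-enal 11 directly. This fallback makes no new compound (F0).

Further compounds
F1 | step 4 | ethyl (2S,3R)-2-(3,4-dimethoxyphenyl)-5-[(E)-3-ethoxy-3-oxoprop-1-en-1-yl]-7-methoxy-2,3-dihydro-1-benzofuran-3-carboxylate (enantiomer of 8, not isolated) | COc1ccc([C@H]2Oc3c(OC)cc(/C=C/C(=O)OCC)cc3[C@H]2C(=O)OCC)cc1OC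
F2 | step 4 | ethyl (2S,3S)-2-(3,4-dimethoxyphenyl)-5-[(E)-3-ethoxy-3-oxoprop-1-en-1-yl]-7-methoxy-2,3-dihydro-1-benzofuran-3-carboxylate (enantiomer of 9) | COc1ccc([C@H]2Oc3c(OC)cc(/C=C/C(=O)OCC)cc3[C@@H]2C(=O)OCC)cc1OC
F3 | step 3 | ethyl (E)-3-{4-[(3,4-dimethoxybenzyl)oxy]-3-(2-ethoxy-2-oxoethyl)-5-methoxyphenyl}prop-2-enoate | CCOC(=O)/C=C/c1cc(OC)c(OCc2ccc(OC)c(OC)c2)c(CC(=O)OCC)c1
F0 | step 6 | none | none
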